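**Retrosynthetic overview**
1. Target 29 ⇐ 1(10)-olefin 28: the C1/C10 oxirane is made last by face-selective peracid C–O bond formation.
2. 28 ⇐ iodo aldehyde 25 + anhydride 26: the ten-membered carbocycle is closed at C3–C4 by a new acylative Cr/Ni alkenyl–aldehyde coupling that forms the C3–O isobutyrate bond in the same step.
3. 25 ⇐ Barbier adduct 22 + epoxy acid 20 (key step): the C8–O bond is made with inversion (Mitsunobu), which sets C8 and brings in the preformed (2S,3S)-epoxyangelate.
4. 22 ⇐ bromomethyl butenolide 8 + aldehyde 16: zinc Barbier allylation (C7–C8), C7 relayed from C6.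
5. 8 ⇐ dienol 5 + acid 6: C6–O ester tether, then ring-closing metathesis; C6 comes from an asymmetric alkynylation. Ring order: lactone, then ten-membered ring, then core oxirane (the side-chain oxirane is made separately).

Assumption: ring positions follow germacrane numbering; the ligand antipode named in step 1 is the one expected to give the stated configuration (the mirror-image ligand is used if the sense proves opposite), the ligand in step 16 is whichever antipode gives (3S)-28, and the zinc Barbier addition in step 12 is taken to follow the closed chair transition state.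

**Route**

Step 1
Reactants: 1 (2E)-but-2-enal; 2 propyne
Product: 3 (2E,4S)-hept-2-en-5-yn-4-ol
Conditions: (R,R)-ProPhenol (10 mol%), Me2Zn (3 equiv), Ph3P=O (20 mol%), toluene, 4 °C
Reagents that add atoms: none
Why: Zinc–ProPhenol alkynylation (catalytic asymmetric alkynylzinc addition, for which enals are a favoured substrate class) delivers the propynyl group to the Re face of the aldehyde and so sets the future C6 centre as 4S.

Step 2
Reactants: 3 (2E,4S)-hept-2-en-5-yn-4-ol
Product: 5 (2Z,4S,5E)-2-iodohepta-2,5-dien-4-ol, via cyclic sodium alkenylalanate 4 (not isolated)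
Conditions: NaAlH2(OCH2CH2OCH3)2, THF, 0 to 23 °C; then I2, −78 to 0 °C
Reagents that add atoms: iodine, [I][I]
Why: Hydroxyl-directed trans-hydroalumination of the propargylic alcohol places aluminium on the distal alkyne carbon in a five-membered alanate, and iodinolysis with retention gives the Z-iodoalkene (iodine cis to the carbinol carbon) that becomes the Z-4,5 ring olefin; the isolated E-propenyl group is not reduced.

Step 3
Reactants: 5 (2Z,4S,5E)-2-iodohepta-2,5-dien-4-ol; 6 2-(bromomethyl)prop-2-enoic acid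
Product: 7 (2Z,4S,5E)-2-iodohepta-2,5-dien-4-yl 2-(bromomethyl)prop-2-enoate
Conditions: N,N'-diisopropylcarbodiimide, DMAP (5 mol%), CH2Cl2, 0 °C
Reagents that add atoms: none
Why: Steglich carbodiimide esterification forms the C6–O bond (the future lactone C–O bond) with retention at the carbinol, and the low DMAP loading at 0 °C keeps attack on the allylic bromide small.

Step 4
Reactants: 7 (2Z,4S,5E)-2-iodohepta-2,5-dien-4-yl 2-(bromomethyl)prop-2-enoate
Product: 8 (5S)-3-(bromomethyl)-5-[(1Z)-2-iodoprop-1-en-1-yl]furan-2(5H)-one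
Conditions: second-generation Grubbs catalyst (5 mol%), CH2Cl2 (5 mM), 40 °C
Reagents that add atoms: none
Why: Ring-closing metathesis between the propenyl group and the acrylate olefin closes the butenolide with loss of propene, while the iodinated trisubstituted olefin is too hindered to react and the stereocentre is untouched.

Step 5
Reactants: 9 pent-3-yn-1-ol
Product: 10 tert-butyl(dimethyl)(pent-3-yn-1-yloxy)silane
Conditions: TBSCl, imidazole, CH2Cl2, 23 °C
Reagents that add atoms: tert-butyldimethylsilyl chloride, CC(C)(C)[Si](C)(C)Cl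
Why: Standard silylation masks the future C3 oxygen through the organometallic steps and the Barbier and Mitsunobu reactions.

Step 6
Reactants: 10 tert-butyl(dimethyl)(pent-3-yn-1-yloxy)silane
Product: 12 tert-butyl{[(3E)-4-iodopent-3-en-1-yl]oxy}dimethylsilane, via alkenylzirconocene chloride 11 (not isolated)
Conditions: Cp2Zr(H)Cl (2 equiv), THF, 23 to 45 °C; then I2, 0 °C
Reagents that add atoms: iodine, [I][I]
Why: Hydrozirconation is a syn addition that, after equilibration with excess Cp2Zr(H)Cl, places zirconium next to the methyl group, and iodinolysis with retention gives the E-iodoalkene that fixes the 1(10)-E geometry.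

Step 7
Reactants: 12 tert-butyl{[(3E)-4-iodopent-3-en-1-yl]oxy}dimethylsilane; 13 oxirane
Product: 15 (3E)-6-{[tert-butyl(dimethyl)silyl]oxy}-3-methylhex-3-en-1-ol, via alkenyllithium 14 (not isolated)
Conditions: t-BuLi (2.1 equiv), Et2O, −78 °C; then 13, −78 to 23 °C
Reagents that add atoms: none
Why: Iodine–lithium exchange keeps the olefin geometry and SN2 opening of oxirane by the alkenyllithium adds C9 and C8 to give the E-trisubstituted homoallylic alcohol.

Step 8
Reactants: 15 (3E)-6-{[tert-butyl(dimethyl)silyl]oxy}-3-methylhex-3-en-1-ol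
Product: 16 (3E)-6-{[tert-butyl(dimethyl)silyl]oxy}-3-methylhex-3-enal
Conditions: Dess–Martin periodinane, NaHCO3, CH2Cl2, 0 °C; used crude
Reagents that add atoms: none
Why: Buffered Dess–Martin oxidation gives the β,γ-unsaturated aldehyde without migration of the olefin into conjugation.

Step 9
Reactants: 17 (2Z)-2-methylbut-2-enoic acid (angelic acid)
Product: 18 (2Z)-2-methylbut-2-en-1-ol
Conditions: LiAlH4, Et2O, 0 °C
Reagents that add atoms: none
Why: Hydride reduction of the acid to the allylic alcohol leaves the trisubstituted Z-olefin untouched.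

Step 10
Reactants: 18 (2Z)-2-methylbut-2-en-1-ol
Product: 19 [(2R,3S)-2,3-dimethyloxiran-2-yl]methanol
Conditions: Ti(OiPr)4 (10 mol%), D-(−)-diisopropyl tartrate (12 mol%), t-BuOOH, 4 Å sieves, CH2Cl2, −20 °C
Reagents that add atoms: tert-butyl hydroperoxide, CC(C)(C)OO
Why: Sharpless asymmetric epoxidation with the D-(−)-tartrate delivers oxygen to the olefin face that gives the (2R,3S)-epoxy alcohol (the L-(+)-tartrate gives its enantiomer), and the Z-olefin fixes the cis relation of CH2OH and the C3 methyl group.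

Step 11
Reactants: 19 [(2R,3S)-2,3-dimethyloxiran-2-yl]methanol
Product: 20 (2S,3S)-2,3-dimethyloxirane-2-carboxylic acid
Conditions: RuCl3 (2 mol%), NaIO4 (3 equiv), MeCN/EtOAc/H2O, 0 to 23 °C
Reagents that add atoms: sodium periodate, [Na+].[O-]I(=O)(=O)=O
Why: RuO4 generated in the flask oxidises the primary alcohol to the acid without opening the oxirane; the geometry is unchanged and only the descriptor at C2 changes from R to S.

Step 12
Reactants: 8 (5S)-3-(bromomethyl)-5-[(1Z)-2-iodoprop-1-en-1-yl]furan-2(5H)-one; 16 (3E)-6-{[tert-butyl(dimethyl)silyl]oxy}-3-methylhex-3-enal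
Product: 22 (4R,5S)-4-[(1S,3E)-6-{[tert-butyl(dimethyl)silyl]oxy}-1-hydroxy-3-methylhex-3-en-1-yl]-5-[(1Z)-2-iodoprop-1-en-1-yl]-3-methylideneoxolan-2-one, via allylzinc bromide 21 (not isolated)
Conditions: Zn dust, THF/sat. aq. NH4Cl (1:1), 0 to 23 °C
Reagents that add atoms: none
Why: In this Barbier allylation the aldehyde adds at C7 anti to the C6 alkenyl group (6,7-trans methylene lactone), and the closed Zimmerman–Traxler chair of the E-configured allylzinc with the aldehyde chain equatorial gives the 7,8-anti (8S) carbinol; the alkenyl iodide is inert to zinc.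

Step 13
Reactants: 22 (4R,5S)-4-[(1S,3E)-6-{[tert-butyl(dimethyl)silyl]oxy}-1-hydroxy-3-methylhex-3-en-1-yl]-5-[(1Z)-2-iodoprop-1-en-1-yl]-3-methylideneoxolan-2-one; 20 (2S,3S)-2,3-dimethyloxirane-2-carboxylic acid
Product: 23 (1R,3E)-6-{[tert-butyl(dimethyl)silyl]oxy}-1-[(2S,3R)-2-[(1Z)-2-iodoprop-1-en-1-yl]-4-methylidene-5-oxooxolan-3-yl]-3-methylhex-3-en-1-yl (2S,3S)-2,3-dimethyloxirane-2-carboxylate
Conditions: PPh3, diisopropyl azodicarboxylate, toluene, 0 to 23 °C (betaine preformed)
Reagents that add atoms: none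
Why: Mitsunobu esterification forms the C8–O bond by SN2 attack of the fairly acidic glycidic carboxylate on the oxyphosphonium, inverting 8S to the required 8R and attaching the epoxyangelate in one step; preforming the betaine keeps free phosphine away from the methylene lactone.

Step 14
Reactants: 23 (silyl ether from step 13)
Product: 24 (1R,3E)-6-hydroxy-1-[(2S,3R)-2-[(1Z)-2-iodoprop-1-en-1-yl]-4-methylidene-5-oxooxolan-3-yl]-3-methylhex-3-en-1-yl (2S,3S)-2,3-dimethyloxirane-2-carboxylate
Conditions: HF·pyridine, pyridine, THF, 0 °C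
Reagents that add atoms: none
Why: Buffered fluoride desilylation frees the primary alcohol without touching the lactone, the esters or the electron-poor glycidate oxirane.

Step 15
Reactants: 24 (primary alcohol from step 14)
Product: 25 (1R,3E)-1-[(2S,3R)-2-[(1Z)-2-iodoprop-1-en-1-yl]-4-methylidene-5-oxooxolan-3-yl]-3-methyl-6-oxohex-3-en-1-yl (2S,3S)-2,3-dimethyloxirane-2-carboxylate
Conditions: Dess–Martin periodinane, NaHCO3, CH2Cl2, 0 °C; used at once
Reagents that add atoms: none
Why: Buffered Dess–Martin oxidation gives the C3 β,γ-unsaturated aldehyde under neutral conditions, so neither the olefin nor the C7 centre is disturbed.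

Step 16
Reactants: 25 (iodo aldehyde from step 15); 26 2-methylpropanoic anhydride
Product: 28 (1(10)E,3S,4Z,6R,7R,8R)-8-{[(2S,3S)-2,3-dimethyloxiran-2-yl]carbonyloxy}-3-(2-methylpropanoyloxy)germacra-1(10),4,11(13)-trien-12,6-olide, via dichlorochromium alkoxide 27 (not isolated)
Conditions: CrCl2 (20 mol%), N-[2-(4-isopropyl-4,5-dihydrooxazol-2-yl)-6-methylphenyl]methanesulfonamide (22 mol%, the enantiomer that delivers the 3S configuration), proton sponge (22 mol%), NiCl2(2,9-dimethyl-1,10-phenanthroline) (5 mol%), Mn (3 equiv), LiCl (2 equiv), 26 (2 equiv), MeCN, 23 °C, slow addition of 25 (final 3 mM)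
Reagents that add atoms: none
Why: Proposed new method: zerovalent nickel inserts into the C4–I bond, the alkenyl group passes with retention of the Z geometry to trivalent chromium held by the chiral sulfonamide, this adds to the C3 aldehyde to close the ten-membered ring with C3 set as S by the ligand, and the hindered anhydride then acylates the trivalent chromium alkoxide so that the isobutyrate is released and the chromium chloride/carboxylate is reduced back to divalent chromium by Mn, the acyl donor taking the role that a chlorosilane or Cp2ZrCl2 plays in the closest known reaction type, the manganese-driven catalytic and ligand-controlled Nozaki–Hiyama–Kishi alkenyl–aldehyde coupling and macrocyclisation.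

Step 17
Reactants: 28 (macrocyclic triene from step 16)
Product: 29 (1R,3S,4Z,6R,7R,8R,10R)-8-{[(2S,3S)-2,3-dimethyloxiran-2-yl]carbonyloxy}-1,10-epoxy-3-(2-methylpropanoyloxy)germacra-4,11(13)-dien-12,6-olide (CNP0117882.1)
Conditions: mCPBA (1.1 equiv), NaHCO3, CH2Cl2, 0 °C
Reagents that add atoms: 3-chloroperoxybenzoic acid, OOC(=O)c1cccc(Cl)c1
Why: Prilezhaev epoxidation picks the only electron-rich olefin (C4=C5 is deactivated by two allylic acyloxy groups and the methylene lactone is electron-poor) and attacks the exposed outer face of the 1(10)-E olefin in the ten-membered ring, giving the trans (1R,10R)-oxirane.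

**Compound list**
1 | (2E)-but-2-enal | C/C=C/C=O | starting material
2 | propyne | CC#C | starting material
3 | (2E,4S)-hept-2-en-5-yn-4-ol | C/C=C/[C@H](O)C#CC | intermediate
4 | cyclic sodium alkenylalanate of 3 (Al on the methyl-bearing olefin carbon, chelated to the carbinol oxygen, two 2-methoxyethoxy ligands) | C/C=C/[C@H]1C=C(C)[Al-](OCCOC)(OCCOC)O1.[Na+] | intermediate (not isolated)
5 | (2Z,4S,5E)-2-iodohepta-2,5-dien-4-ol | C/C=C/[C@H](O)/C=C(/C)I | intermediate
6 | 2-(bromomethyl)prop-2-enoic acid | C=C(CBr)C(=O)O | starting material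
7 | (2Z,4S,5E)-2-iodohepta-2,5-dien-4-yl 2-(bromomethyl)prop-2-enoate | C/C=C/[C@H](OC(=O)C(=C)CBr)/C=C(/C)I | intermediate
8 | (5S)-3-(bromomethyl)-5-[(1Z)-2-iodoprop-1-en-1-yl]furan-2(5H)-one | O=C1O[C@H](/C=C(/C)I)C=C1CBr | intermediate
9 | pent-3-yn-1-ol | CC#CCCO | starting material
10 | tert-butyl(dimethyl)(pent-3-yn-1-yloxy)silane | CC#CCCO[Si](C)(C)C(C)(C)C | intermediate
11 | chlorobis(cyclopentadienyl)[(2E)-5-silyloxypent-2-en-2-yl]zirconium | C/C(=C\CCO[Si](C)(C)C(C)(C)C)[Zr](Cl)(C1C=CC=C1)C1C=CC=C1 | intermediate (not isolated)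
12 | tert-butyl{[(3E)-4-iodopent-3-en-1-yl]oxy}dimethylsilane | C/C(I)=C\CCO[Si](C)(C)C(C)(C)C | intermediate
13 | oxirane | C1CO1 | starting material
14 | [(2Z)-5-{[tert-butyl(dimethyl)silyl]oxy}pent-2-en-2-yl]lithium | C/C([Li])=C\CCO[Si](C)(C)C(C)(C)C | intermediate (not isolated)
15 | (3E)-6-{[tert-butyl(dimethyl)silyl]oxy}-3-methylhex-3-en-1-ol | OCC/C(C)=C/CCO[Si](C)(C)C(C)(C)C | intermediate
16 | (3E)-6-{[tert-butyl(dimethyl)silyl]oxy}-3-methylhex-3-enal | O=CC/C(C)=C/CCO[Si](C)(C)C(C)(C)C | intermediate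
17 | (2Z)-2-methylbut-2-enoic acid (angelic acid) | C/C=C(/C)C(=O)O | starting material
18 | (2Z)-2-methylbut-2-en-1-ol | C/C=C(/C)CO | intermediate
19 | [(2R,3S)-2,3-dimethyloxiran-2-yl]methanol | OC[C@@]1(C)O[C@H]1C | intermediate
20 | (2S,3S)-2,3-dimethyloxirane-2-carboxylic acid | OC(=O)[C@@]1(C)O[C@H]1C | intermediate
21 | {(5S)-5-[(1Z)-2-iodoprop-1-en-1-yl]-2-oxo-2,5-dihydrofuran-3-yl}methylzinc bromide | O=C1O[C@H](/C=C(/C)I)C=C1C[Zn]Br | intermediate (not isolated)
22 | (4R,5S)-4-[(1S,3E)-6-{[tert-butyl(dimethyl)silyl]oxy}-1-hydroxy-3-methylhex-3-en-1-yl]-5-[(1Z)-2-iodoprop-1-en-1-yl]-3-methylideneoxolan-2-one | C=C1C(=O)O[C@H](/C=C(/C)I)[C@H]1[C@@H](O)C/C(C)=C/CCO[Si](C)(C)C(C)(C)C | intermediate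
23 | (1R,3E)-6-{[tert-butyl(dimethyl)silyl]oxy}-1-[(2S,3R)-2-[(1Z)-2-iodoprop-1-en-1-yl]-4-methylidene-5-oxooxolan-3-yl]-3-methylhex-3-en-1-yl (2S,3S)-2,3-dimethyloxirane-2-carboxylate | C=C1C(=O)O[C@H](/C=C(/C)I)[C@H]1[C@H](OC(=O)[C@@]2(C)O[C@H]2C)C/C(C)=C/CCO[Si](C)(C)C(C)(C)C | intermediate
24 | (1R,3E)-6-hydroxy-1-[(2S,3R)-2-[(1Z)-2-iodoprop-1-en-1-yl]-4-methylidene-5-oxooxolan-3-yl]-3-methylhex-3-en-1-yl (2S,3S)-2,3-dimethyloxirane-2-carboxylate | C=C1C(=O)O[C@H](/C=C(/C)I)[C@H]1[C@H](OC(=O)[C@@]2(C)O[C@H]2C)C/C(C)=C/CCO | intermediate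
25 | (1R,3E)-1-[(2S,3R)-2-[(1Z)-2-iodoprop-1-en-1-yl]-4-methylidene-5-oxooxolan-3-yl]-3-methyl-6-oxohex-3-en-1-yl (2S,3S)-2,3-dimethyloxirane-2-carboxylate | C=C1C(=O)O[C@H](/C=C(/C)I)[C@H]1[C@H](OC(=O)[C@@]2(C)O[C@H]2C)C/C(C)=C/CC=O | intermediate
26 | 2-methylpropanoic anhydride | CC(C)C(=O)OC(=O)C(C)C | starting material
27 | dichlorochromium alkoxide of the (3S)-macrocyclic carbinol (sulfonamide ligand omitted) | C=C1C(=O)O[C@@H]2/C=C(/C)[C@@H](O[Cr](Cl)Cl)C/C=C(\C)C[C@@H](OC(=O)[C@@]3(C)O[C@H]3C)[C@@H]12 | intermediate (not isolated)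
28 | (1(10)E,3S,4Z,6R,7R,8R)-8-{[(2S,3S)-2,3-dimethyloxiran-2-yl]carbonyloxy}-3-(2-methylpropanoyloxy)germacra-1(10),4,11(13)-trien-12,6-olide | C=C1C(=O)O[C@@H]2/C=C(/C)[C@@H](OC(=O)C(C)C)C/C=C(\C)C[C@@H](OC(=O)[C@@]3(C)O[C@H]3C)[C@@H]12 | intermediate
29 | (1R,3S,4Z,6R,7R,8R,10R)-8-{[(2S,3S)-2,3-dimethyloxiran-2-yl]carbonyloxy}-1,10-epoxy-3-(2-methylpropanoyloxy)germacra-4,11(13)-dien-12,6-olide | C=C1C(=O)O[C@@H]2/C=C(/C)[C@@H](OC(=O)C(C)C)C[C@H]3O[C@]3(C)C[C@@H](OC(=O)[C@@]3(C)O[C@H]3C)[C@@H]12 | target

**Step count and risks**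
Total step count: 17. Longest linear sequence: 10 steps (steps 1–4, then 12–17; the branch through steps 5–8 is equally long).

Three steps most likely to fail:

Step 16 (proposed new acylative ring closure). The acyl donor may not turn over chromium, nickel may acylate the alkenyl group, or the C3 selectivity may be poor. The fallback uses known chemistry and sets out from 25. Stoichiometric CrCl2 (4 equiv) with NiCl2 (1 mol%) in degassed DMSO/THF at 2 mM, without acyl donor, is the classical Nozaki–Hiyama–Kishi ring closure and gives the free allylic alcohol. The (3S)-allylic alcohol F1 is acylated with 26 and DMAP. Its (3R)-epimer F2 is instead treated with 2-methylpropanoic acid, PPh3 and diisopropyl azodicarboxylate (Mitsunobu inversion). Both paths come back to the route at 28.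

Step 13 (Mitsunobu at the hindered C8 carbinol). Elimination towards C7 or C9, or slow substitution, may win. The fallback sets out from 22 and fixes C8 by hydride delivery instead of C–O inversion. Buffered Dess–Martin oxidation gives the C8 ketone F3, which is used at once to avoid migration of the methylene into conjugation. Reduction with (S)-Me-CBS oxazaborolidine and catecholborane at −78 °C gives the (8R)-alcohol F4. Esterification of F4 with 20 using N,N'-diisopropylcarbodiimide and DMAP (retention) comes back to the route at 23. The same retentive acylation applies directly if step 12 should deliver the (8R)-alcohol F4 itself.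

Step 17 (facial selectivity of the last epoxidation). The macrocycle may present the wrong olefin face or give a mixture. The fallback sets out from 28 and replaces substrate control by catalyst control: a Shi epoxidation with the fructose-derived ketone antipode matched to the (1R,10R)-oxirane, Oxone, buffered at pH 8, MeCN/dimethoxymethane/H2O, 0 °C. It comes back to the route at 29 and makes no new compound (F0).

**Further compounds**
F1 | step 16 | (1(10)E,3S,4Z,6R,7R,8R)-8-{[(2S,3S)-2,3-dimethyloxiran-2-yl]carbonyloxy}-3-hydroxygermacra-1(10),4,11(13)-trien-12,6-olide | C=C1C(=O)O[C@@H]2/C=C(/C)[C@@H](O)C/C=C(\C)C[C@@H](OC(=O)[C@@]3(C)O[C@H]3C)[C@@H]12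
F2 | step 16 | (1(10)E,3R,4Z,6R,7R,8R)-8-{[(2S,3S)-2,3-dimethyloxiran-2-yl]carbonyloxy}-3-hydroxygermacra-1(10),4,11(13)-trien-12,6-olide | C=C1C(=O)O[C@@H]2/C=C(/C)[C@H](O)C/C=C(\C)C[C@@H](OC(=O)[C@@]3(C)O[C@H]3C)[C@@H]12
F3 | step 13 | (4S,5S)-4-[(3E)-6-{[tert-butyl(dimethyl)silyl]oxy}-3-methylhex-3-enoyl]-5-[(1Z)-2-iodoprop-1-en-1-yl]-3-methylideneoxolan-2-one | C=C1C(=O)O[C@H](/C=C(/C)I)[C@H]1C(=O)C/C(C)=C/CCO[Si](C)(C)C(C)(C)C
F4 | step 13 | (4R,5S)-4-[(1R,3E)-6-{[tert-butyl(dimethyl)silyl]oxy}-1-hydroxy-3-methylhex-3-en-1-yl]-5-[(1Z)-2-iodoprop-1-en-1-yl]-3-methylideneoxolan-2-one | C=C1C(=O)O[C@H](/C=C(/C)I)[C@H]1[C@H](O)C/C(C)=C/CCO[Si](C)(C)C(C)(C)C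
F0 | step 17 | none | none
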